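Assumption: the target is a planar, achiral flavone with no stereocentre, stereogenic axis or stereogenic double bond. There is no enantiomer to select, and the SMILES of compounds 1 to 7 carry no stereo descriptors. Compound 5 is drawn as the diketo tautomer, although it exists largely as the enol.

**Retrosynthetic overview**
1. Target 7 ⇒ symmetric 2,6-dibromoaryl 1,3-diketone 5. Two C–O bonds are cut in one operation: O1–C8a (closure of ring C) and C5–OMe.
2. Diketone 5 ⇒ dibromo ketone 3 + ester 4. This is a crossed Claisen condensation that forms the C3–C2 bond.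
3. Ketone 3 ⇒ 3',4',5'-trimethoxyacetophenone 1 by twofold nuclear bromination of the two equivalent ring positions.
4. Ring order: rings A and B are bought as benzenoid starting materials. Ring C (the pyranone) is the only ring made, and it is made in the last step.

**Route**

Step 1
Reactants: 1 3',4',5'-trimethoxyacetophenone
Product: 3 1-(2,6-dibromo-3,4,5-trimethoxyphenyl)ethan-1-one, via monobromo ketone 2 (not isolated)
Conditions: NBS (2.3 equiv), MeCN, dark, 0 °C → 50 °C
Reagents that add atoms: N-bromosuccinimide, O=C1CCC(=O)N1Br
Why: Electrophilic aromatic bromination (SEAr) with NBS in polar MeCN works because the only two ring C–H positions (C2 and C6) are equivalent and ortho/para to methoxy groups, so twofold bromination can give only one isomer, while dark, acid-free conditions hold back α-bromination of the methyl ketone; no stereocentre is formed.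

Step 2
Reactants: 3 1-(2,6-dibromo-3,4,5-trimethoxyphenyl)ethan-1-one, 4 methyl 3-hydroxy-4,5-dimethoxybenzoate
Product: 5 1-(2,6-dibromo-3,4,5-trimethoxyphenyl)-3-(3-hydroxy-4,5-dimethoxyphenyl)propane-1,3-dione
Conditions: KOtBu (3.5 equiv), THF, 0 → 55 °C; then 1 M HCl
Reagents that add atoms: none
Why: In this crossed Claisen condensation only 3 can enolise and only 4 can donate an acyl group, the phenoxide of 4 is meta to the ester and hardly deactivates it, neither bromine has an ortho hydrogen (no aryne), and formation of the stabilised diketonate pulls the equilibrium to product; no stereocentre is formed.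

Step 3
Reactants: 5 1-(2,6-dibromo-3,4,5-trimethoxyphenyl)-3-(3-hydroxy-4,5-dimethoxyphenyl)propane-1,3-dione
Product: 7 3'-hydroxy-5,6,7,8,4',5'-hexamethoxyflavone, via 5-bromoflavone 6 (not isolated)
Conditions: CuBr (20 mol%), NaOMe (8 equiv, 25 wt% in MeOH), DMF, N2, 110 °C, 8 h; then 2 M HCl, 50 °C, 30 min
Reagents that add atoms: sodium methoxide, C[O-].[Na+]
Why: Proposed new method: a self-ligated, copper-catalysed desymmetrising double C–O coupling in which the two equivalent C–Br bonds of ring A are spent on two different oxygen nucleophiles in one pot; NaOMe turns 5 into its β-diketonate, an O,O-chelate of the kind normally added as a ligand in Ullmann ether couplings, so monovalent copper is held next to an ortho C–Br bond, inserts to a trivalent copper aryl and reductively eliminates the enolate O–C8a bond to close ring C as 6 (only the oxygen on the ring B side can reach, through a six-membered ring), after which the C4 carbonyl of 6, peri to C5–Br, both chelates CuOMe and activates that carbon so that methoxide replaces the second bromine; any other order of events (methoxylation first, then displacement of the remaining Br or of an ortho OMe by the enolate oxygen) ends in the same 7, and the acidic finish recloses any ring-opened 2-hydroxyaryl diketone; the closest known reaction types are the base- or copper-mediated intramolecular O-arylation of 1-(2-haloaryl)-1,3-diketones to chromones and the CuBr/NaOMe Ullmann-type methoxylation of bromoflavones and unprotected bromophenols, which have not been merged on a 2,6-dibromoaryl diketone; no stereocentre is formed.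

**Compound list**
1 | 3',4',5'-trimethoxyacetophenone | CC(=O)c1cc(OC)c(OC)c(OC)c1 | starting material
2 | 1-(2-bromo-3,4,5-trimethoxyphenyl)ethan-1-one | CC(=O)c1cc(OC)c(OC)c(OC)c1Br | intermediate
3 | 1-(2,6-dibromo-3,4,5-trimethoxyphenyl)ethan-1-one | CC(=O)c1c(Br)c(OC)c(OC)c(OC)c1Br | intermediate
4 | methyl 3-hydroxy-4,5-dimethoxybenzoate | COC(=O)c1cc(O)c(OC)c(OC)c1 | starting material
5 | 1-(2,6-dibromo-3,4,5-trimethoxyphenyl)-3-(3-hydroxy-4,5-dimethoxyphenyl)propane-1,3-dione | O=C(CC(=O)c1cc(O)c(OC)c(OC)c1)c1c(Br)c(OC)c(OC)c(OC)c1Br | intermediate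
6 | 5-bromo-2-(3-hydroxy-4,5-dimethoxyphenyl)-6,7,8-trimethoxy-4H-chromen-4-one | COc1cc(-c2cc(=O)c3c(Br)c(OC)c(OC)c(OC)c3o2)cc(O)c1OC | intermediate
7 | 3'-hydroxy-5,6,7,8,4',5'-hexamethoxyflavone | COc1cc(-c2cc(=O)c3c(OC)c(OC)c(OC)c(OC)c3o2)cc(O)c1OC | target

**Step count**
Total step count: 3.
Longest linear sequence: 3 (1 → 3 → 5 → 7).

**Steps most likely to fail, highest risk first**

Step 3 (the proposed new step).
- Risks: hydrodebromination at C5, which would give the 5-H flavone; slow methoxylation of the doubly flanked C5–Br; diaryl ether formation through the free phenoxide.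
- The fallback uses known chemistry only. It sets out from 3 and comes back at 7, and it places the ring oxygen on ring A before the fragments are joined.
- Twofold Ullmann-type methoxylation of 3 (NaOMe, CuBr, DMF/MeOH, 110 °C) gives 1-(2,3,4,5,6-pentamethoxyphenyl)ethan-1-one F4.
- BCl3 (1.1 equiv, CH2Cl2, −20 °C) chelates to the ketone and removes only one ortho methyl, giving 1-(2-hydroxy-3,4,5,6-tetramethoxyphenyl)ethan-1-one F5.
- Claisen–Schmidt condensation of F5 with bought 3-hydroxy-4,5-dimethoxybenzaldehyde F6 (KOH, EtOH, rt) gives (E)-1-(2-hydroxy-3,4,5,6-tetramethoxyphenyl)-3-(3-hydroxy-4,5-dimethoxyphenyl)prop-2-en-1-one F7.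
- I2 (10 mol%) in DMSO at 120 °C then closes ring C by oxa-Michael addition and dehydrogenation to give 7.

Step 2.
- Risks: the dianion mixture (phenoxide plus enolate) may be poorly soluble, and the phenoxide-bearing ester may be too sluggish an acyl donor.
- The fallback sets out from 4 and comes back at 5. It gives up the protecting-group-free condensation.
- MOMCl and iPr2NEt in CH2Cl2 convert 4 into methyl 3,4-dimethoxy-5-(methoxymethoxy)benzoate F2.
- Claisen condensation of F2 with 3 (NaH, THF, reflux) gives 1-(2,6-dibromo-3,4,5-trimethoxyphenyl)-3-[3,4-dimethoxy-5-(methoxymethoxy)phenyl]propane-1,3-dione F3.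
- HCl in MeOH at 40 °C unmasks the phenol of F3 to give 5.

Step 1.
- Risks: the second nuclear bromination is slower than the first, so α-bromination of the methyl ketone may compete.
- The fallback sets out from 1 and comes back at 3. It accepts α-bromination and then repairs it.
- Excess Br2 in AcOH (3.5 equiv, 40 °C) brominates both ring positions and the methyl group, giving 2-bromo-1-(2,6-dibromo-3,4,5-trimethoxyphenyl)ethan-1-one F1.
- Zn dust in AcOH at rt reduces only the α-C–Br bond, the known reductive dehalogenation of α-halo ketones. The aryl bromides are inert, and the product is 3.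

**Further compounds**
F1 | step 1 | 2-bromo-1-(2,6-dibromo-3,4,5-trimethoxyphenyl)ethan-1-one | O=C(CBr)c1c(Br)c(OC)c(OC)c(OC)c1Br
F2 | step 2 | methyl 3,4-dimethoxy-5-(methoxymethoxy)benzoate | COCOc1cc(C(=O)OC)cc(OC)c1OC
F3 | step 2 | 1-(2,6-dibromo-3,4,5-trimethoxyphenyl)-3-[3,4-dimethoxy-5-(methoxymethoxy)phenyl]propane-1,3-dione | COCOc1cc(C(=O)CC(=O)c2c(Br)c(OC)c(OC)c(OC)c2Br)cc(OC)c1OC
F4 | step 3 | 1-(2,3,4,5,6-pentamethoxyphenyl)ethan-1-one | CC(=O)c1c(OC)c(OC)c(OC)c(OC)c1OC
F5 | step 3 | 1-(2-hydroxy-3,4,5,6-tetramethoxyphenyl)ethan-1-one | CC(=O)c1c(O)c(OC)c(OC)c(OC)c1OC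
F6 | step 3 | 3-hydroxy-4,5-dimethoxybenzaldehyde (bought) | O=Cc1cc(O)c(OC)c(OC)c1
F7 | step 3 | (E)-1-(2-hydroxy-3,4,5,6-tetramethoxyphenyl)-3-(3-hydroxy-4,5-dimethoxyphenyl)prop-2-en-1-one | O=C(/C=C/c1cc(O)c(OC)c(OC)c1)c1c(O)c(OC)c(OC)c(OC)c1OC
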